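## Structural features

The target 18 is an isoflavone: a benzopyran-4-one in which the benzo ring (ring A) and the pyranone (ring C) share C4a–C8a, and a separate benzene (ring B) is bonded through C1' to C3 of ring C. Ring A carries free hydroxyls at C5 and C7 (phloroglucinol pattern), with the C5 hydroxyl hydrogen-bonded to the C4 carbonyl. Ring B carries a methoxy group at C4' and, ortho to it, a 3-methylbut-2-enyl (prenyl) group at C3'. There is no stereocentre, so no stereochemical relationship needs control. The fragile parts are the trisubstituted prenyl alkene and its doubly activated CH2 (strong acid, hydrogen chloride, hydrogenation, oxidants), the electron-rich phenols of ring A, and C2 of the chromone, which amines and hydroxide attack with ring opening. The real difficulty is to close ring C between a very electron-rich ring A and a C3 aryl group with one regiochemistry and without strongly acidic acylation conditions, and to introduce the prenyl group in its linear form. The key step exploits the fact that C2 is an unsubstituted CH, C4 a carbonyl and C3 the carbon bearing ring B. C2, C3 and C4 therefore map onto the two carboxyl carbons and the central carbon of an arylmalonate, and O1, C8a and C4a onto a 3,5-dioxygenated phenol whose two ortho carbons are equivalent by symmetry.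

## Logic of the disconnections

18 to 15. No skeletal bond is cut. The two free hydroxyls of ring A are traced back to acetal-protected oxygens, and the C4 carbonyl to a C4 methyl enol ether next to a C2 hemiacetal. One acid treatment can then transpose the oxygen pattern of ring C and unmask ring A together, so the endgame is a single operation. The forward step must ionise at C2, hydrolyse at C4 and cleave two acetals faster than the acid adds to the prenyl alkene.

15 to 14. The C2–H bond is removed, returning C2 to the lactone level. A lactone is what a double acylation of a phenol delivers, so this is the price of the ring construction below; the gain is a stable heterocycle. The forward hydride addition must stop at the hemiacetal and attack C2 directly, not C4 in conjugate fashion.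

14 to 13. The O4–CH3 bond is cut. The C4 hydroxyl of 13 belongs to a vinylogous carboxylic acid whose salt would resist hydride and whose tautomers blur the difference between C2 and C4; capping O4 freezes the 2-oxo form. The forward step must alkylate O4 in preference to O2 (C3 is blocked by ring B).

13 to 2 and 9. O1–C2 and C4–C4a are cut, the two bonds that stitch a three-carbon malonyl unit to ring A. Both fragments are mirror-symmetric, so the two carboxyl carbons of 9 and the two ortho carbons of 2 are interchangeable and only one constitution can form. The target is split into two pieces of similar size. The forward step must acylate oxygen first and then the ortho carbon, must not stop at a diaryl malonate, and must spare the acetals of 2 and the alkene of 9.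

9 to 7 and 8. The two acyl–oxygen bonds are cut. Aryloxy leaving groups of this acidity make both carboxyls transferable by heat alone, and the activating group is a commodity phenol. The forward esterification must be cold and neutral, because 7 decarboxylates easily and its alkene is sensitive to hydrogen chloride.

7 to 5. The bond between the benzylic carbon and one carboxyl carbon is cut, leaving an arylacetic acid. The malonate problem is reduced to a one-carbon homologation. The forward step needs C-carboxylation of a dianion to outrun proton exchange with the more acidic product.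

5 to 3 and 4. The bond between C3' of ring B and the allylic CH2 is cut. This separates the sensitive five-carbon unit from a commercial bromoarene that already has the methoxy and acetic acid groups in place. The forward coupling must give the linear isomer, not the 1,1-dimethylallyl isomer.

2 to 1. Two O–CH2 bonds are cut, leading to a symmetric triol. The forward double alkylation is statistical, so 2 must be separated from its lower and higher homologues. This is accepted because 1 is cheap and the step opens its branch.

## Other disconnections considered

Alternative 1: Only C4–C4a is cut; O1–C2 and the C2=C3 double bond are already present in the aryloxyacrylic acid (Z)-2-(3-bromo-4-methoxyphenyl)-3-[3,5-di(propan-2-yloxy)phenoxy]prop-2-enoic acid A2. In the forward direction the carboxyl group of A2 is activated (acid chloride with a Lewis acid, or a dehydrating strong acid) and acylates the ortho carbon of the symmetric ring A. This closes the pyranone and would give 3-(3-bromo-4-methoxyphenyl)-5,7-di(propan-2-yloxy)chromen-4-one A1 as the product of the key step.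
- In its favour: in A1 ring C arrives at the chromone oxidation level, so the methylation and reduction of the chosen plan are not needed; on this point the alternative is better. With O1–C2 preformed and ring A symmetric, the constitution is fixed by connectivity, which makes it the equal of the chosen plan in that respect.
- Against it here: an acylium-type cyclisation needs strong acid, which excludes acetal protection and a prenyl group. Hence the isopropyl ethers and the bromine placeholder, and hence two late operations on the most valuable material. The first is dealkylation of A1 with BCl3 to 3-(3-bromo-4-methoxyphenyl)-5,7-dihydroxychromen-4-one A3. The second is an allyl cross-coupling of A3 with 4 to reach 18, whose linear/branched selectivity is then tested at the very end. The acid A2 must also have carboxyl and aryloxy groups cis, or be able to isomerise.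
- Comparison: both plans close ring C by electrophilic substitution at the same carbon, the chosen one with a neutral ketene and no added acid, the alternative with a cationic acyl species. The step counts are close (about seven to eight operations each). The difference is where the risk sits: early and on cheap material in the chosen plan, late in the alternative.

Alternative 2: Ring B is cut at C1'–C2' and C5'–C6' and is not aromatic at the key stage. An enamine formed from 2-[5,7-bis(methoxymethoxy)-4-oxochromen-3-yl]acetaldehyde A5 and a secondary amine would add through its α-carbon to the methylene of 6-methyl-3-methylidenehept-5-en-2-one A6. The methyl ketone of A6 would then condense with the aldehyde carbon (Robinson-type annulation) to give cis-4-[5,7-bis(methoxymethoxy)-4-oxochromen-3-yl]-6-(3-methylbut-2-enyl)cyclohex-2-en-1-one A4 as a racemate. Dehydrogenation of A4 to the phenol and O-methylation would follow.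
- In its favour: the prenyl group enters as an ordinary substituent of the enone A6, so the linear/branched problem of allyl–aryl coupling does not arise; here the alternative is better. The substitution pattern of ring B is fixed by connectivity, and the two stereocentres of A4 vanish on aromatisation, so in stereochemical demand it is level with the chosen plan (none).
- Against it here: the secondary amine needed for enamine formation is also a nucleophile for C2 of the chromone, whose ring would open to an enaminoketone. The aldehyde A5 is enolisable and prone to self-condensation. The aromatisation needs an oxidant or dehydrogenation catalyst that must spare the doubly activated CH2 and the alkene of the prenyl group.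
- Comparison: rings A and C still have to be made first (A5 is several steps from a simple chromone), and aromatisation plus methylation add two steps after the key step, so the sequence is clearly longer. The conjugate addition–aldol sequence is reliable in itself; the weakness lies in the functional groups around it.

Alternative 3: Ring A is cut at C5–C6, C7–C8 and C4a–C5 and is grown on a preformed pyranone. Irradiation of 2-(2-diazoacetyl)-5-[4-methoxy-3-(3-methylbut-2-enyl)phenyl]pyran-4-one A8 would trigger a Wolff rearrangement to a pyranonyl vinylketene, which would undergo [2+2] cycloaddition with ethynyloxy-tri(propan-2-yl)silane A9. Four-electron opening of the cyclobutenone, six-electron electrocyclisation onto the pyranone double bond and tautomerisation (a Danheiser benzannulation) would give 5-hydroxy-3-[4-methoxy-3-(3-methylbut-2-enyl)phenyl]-7-(triisopropylsilyloxy)chromen-4-one A7 as the product of the key step.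
- In its favour: three C–C bonds and ring A form in one operation, with regiochemistry set by the polarity of ketene and siloxyalkyne. In A7 the C5 hydroxyl is born free and the C7 oxygen is a silyl ether, so a single fluoride treatment of A7 would reach 18 with no acid near the prenyl group. In endgame length and mildness this alternative is better than the chosen plan, and it needs no oxidation-level correction.
- Against it here: the diazoketone A8 already contains rings B and C, and a 5-aryl-4-pyranone-2-carboxylic acid derivative with the prenylated aryl group is a problem of about the same size as the chromone itself, before diazoketone formation. 4-Pyranones absorb and rearrange under the irradiation needed for the Wolff step, the prenyl alkene can trap the carbene or the ketene, and the alkyne A9 is hydrolytically sensitive.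
- Comparison: the chosen plan draws ring A from 1 in one step and uses only thermal, polar chemistry. The overall step count would hardly be lower, because what is saved after the key step is spent before it.

Key step: step 5

Remark on the chemistry: 9 is reached through the free acids (coupling on 3 itself, direct carboxylation of the dianion) to shorten its preparation; the condensation is run in boiling toluene with slow addition of 2, not in a melt, to protect the acetals and the alkene; in step 8 the lactol is assumed to go to the chromone before the acetals are cleaved, so 17 is written as the intermediate, and the reverse order would end at the same product; 11 and 15 each contain one stereocentre, form as racemates and lose it in the next event.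

Step 1
Reactants: 1 phloroglucinol (benzene-1,3,5-triol)
Product: 2 3,5-bis(methoxymethoxy)phenol
Conditions: MOMCl (2.0 equiv), iPr2NEt (2.2 equiv), THF, 0 °C to rt; chromatography
Reagents that add atoms: chloromethyl methyl ether, COCCl
Why: Base-mediated O-alkylation of a phenol by an α-chloro ether (acetal formation); the three hydroxyls are equivalent, so the bis-ether is a single constitution and is separated from the mono- and tris-ethers, which acid returns to 1.

Step 2
Reactants: 3 2-(3-bromo-4-methoxyphenyl)acetic acid; 4 3-methylbut-2-enylboronic acid pinacol ester [4,4,5,5-tetramethyl-2-(3-methylbut-2-enyl)-1,3,2-dioxaborolane]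
Product: 5 2-[4-methoxy-3-(3-methylbut-2-enyl)phenyl]acetic acid
Conditions: [(C3H5)PdCl]2 (1.5 mol %), tBuXPhos (6 mol %), K3PO4 (aq, 4 equiv), MeCN, 70 °C; then 1 M HCl
Reagents that add atoms: none
Why: Suzuki–Miyaura coupling of an allylboronate after oxidative addition of zerovalent palladium into the C–Br bond; the bulky di-tert-butylbiarylphosphine (2-di-tert-butylphosphino-2',4',6'-triisopropylbiphenyl) should make the allylpalladium intermediate equilibrate to its less hindered primary σ-allyl form before reductive elimination, giving the linear prenyl arene rather than the 1,1-dimethylallyl isomer. The carboxylate is a spectator and allows purification by acid–base extraction.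

Step 3
Reactants: 5 2-[4-methoxy-3-(3-methylbut-2-enyl)phenyl]acetic acid
Product: 7 2-[4-methoxy-3-(3-methylbut-2-enyl)phenyl]propanedioic acid, via dilithium enediolate 6 (not isolated)
Conditions: LiN(iPr)2 (2.3 equiv), THF, −78 to 0 °C; cannulated into CO2-saturated THF, −78 °C; 1 M HCl, 0 °C
Reagents that add atoms: carbon dioxide, O=C=O
Why: Carboxylation of the dianion of an arylacetic acid (Ivanov-type reaction); inverse addition into excess CO2 keeps C-carboxylation ahead of proton transfer from the more acidic product, and cold acidification with evaporation below 25 °C avoids decarboxylation.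

Step 4
Reactants: 7 2-[4-methoxy-3-(3-methylbut-2-enyl)phenyl]propanedioic acid; 8 2,4,6-trichlorophenol (2.2 equiv)
Product: 9 bis(2,4,6-trichlorophenyl) 2-[4-methoxy-3-(3-methylbut-2-enyl)phenyl]propanedioate
Conditions: DCC (2.1 equiv), EtOAc, −10 to 20 °C; filtration; crystallisation
Reagents that add atoms: none
Why: Carbodiimide esterification to an aryl active ester, the method used for trichlorophenyl esters of amino acids; it is neutral and cold, so neither the alkene nor the malonic acid is endangered, which the usual POCl3 procedure with its hydrogen chloride would not guarantee.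

Step 5
Reactants: 2 3,5-bis(methoxymethoxy)phenol; 9 bis(2,4,6-trichlorophenyl) 2-[4-methoxy-3-(3-methylbut-2-enyl)phenyl]propanedioate
Product: 13 4-hydroxy-3-[4-methoxy-3-(3-methylbut-2-enyl)phenyl]-5,7-bis(methoxymethoxy)chromen-2-one, via ketene ester 10 (not isolated), via mixed malonate 11 (not isolated), via acylketene 12 (not isolated)
Conditions: 2 (1.0 equiv) added over 2 h to 9 (1.0 equiv), PhMe, 110 °C, N2; then 2 h
Reagents that add atoms: none
Why: Enolisation of 9 and loss of one molecule of 8 should give the ketene 10, whose central carbon is attacked by the hydroxyl of 2 to form O1–C2 in the mixed malonate 11; a second loss of 8 gives the acylketene 12, now tethered to ring A through the ester oxygen. The ortho carbon of ring A then attacks the ketene carbon through a six-membered transition state (intramolecular Friedel–Crafts-type acylation, 6-exo-dig with respect to the ketene C=O), forming C4–C4a and closing ring C; proton shifts restore the arene and leave the 4-hydroxy-2-oxo tautomer. The closest known reaction type is the thermal cyclocondensation of bis(2,4,6-trichlorophenyl) malonates with phenols to 4-hydroxycoumarins, and for so electron-rich a phenol the temperature of boiling toluene should suffice. No stereocentre is formed; the malonate carbon of 11 is a transient racemic centre that becomes sp2. The step needs C-acylation to win over a second O-acylation: the tether makes the C-attack intramolecular, the attacked carbon is activated by an ortho and a para acetal oxygen as well as the ester oxygen, and slow addition of 2 keeps free phenol scarce. Any diaryl malonate that does form can re-enter through 12 by thermal loss of 2. Regiochemistry cannot go wrong, because both ortho carbons of 2 and both carboxyls of 9 are equivalent and the para carbon cannot reach the tethered ketene. Boiling toluene is preferred to a melt so that the acetals of 2 and the prenyl alkene meet only the weakly acidic 8 at moderate temperature.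

Step 6
Reactants: 13 4-hydroxy-3-[4-methoxy-3-(3-methylbut-2-enyl)phenyl]-5,7-bis(methoxymethoxy)chromen-2-one
Product: 14 4-methoxy-3-[4-methoxy-3-(3-methylbut-2-enyl)phenyl]-5,7-bis(methoxymethoxy)chromen-2-one
Conditions: Me2SO4 (1.3 equiv), K2CO3, acetone, 56 °C
Reagents that add atoms: dimethyl sulfate, COS(=O)(=O)OC
Why: O-Alkylation of the potassium salt of a vinylogous carboxylic acid with a hard methylating agent; C3 is blocked by ring B, and alkylation at O4 retains the lactone, so the 4-methoxycoumarin should be the main product.

Step 7
Reactants: 14 4-methoxy-3-[4-methoxy-3-(3-methylbut-2-enyl)phenyl]-5,7-bis(methoxymethoxy)chromen-2-one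
Product: 15 4-methoxy-3-[4-methoxy-3-(3-methylbut-2-enyl)phenyl]-5,7-bis(methoxymethoxy)-2H-chromen-2-ol (racemic lactol)
Conditions: iBu2AlH (1.2 equiv), CH2Cl2, −78 °C; MeOH, then KNaC4H4O6 (aq)
Reagents that add atoms: none
Why: Partial reduction of a lactone to a lactol, a known reaction of coumarins; at −78 °C the aluminium-bound tetrahedral adduct should not collapse before work-up, and iBu2AlH in a non-coordinating solvent adds 1,2 to the carbonyl, not at the hindered C4. The new C2 hemiacetal centre forms as a racemate and is removed in step 8.

Step 8
Reactants: 15 4-methoxy-3-[4-methoxy-3-(3-methylbut-2-enyl)phenyl]-5,7-bis(methoxymethoxy)-2H-chromen-2-ol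
Product: 18 5,7-dihydroxy-3-[4-methoxy-3-(3-methylbut-2-enyl)phenyl]chromen-4-one, via chromenylium chloride 16 (not isolated), via bis(methoxymethyl) isoflavone 17 (not isolated)
Conditions: HCl (3 M aq)/MeOH (1:5), 50 °C
Reagents that add atoms: water, O
Why: Acid ionises the allylic hemiacetal to the 4-methoxybenzopyrylium ion 16; water adds at C4 and methanol leaves (the oxygen-heterocycle counterpart of a Stork–Danheiser transposition) to give the chromone 17, whose two methoxymethyl ethers are then transacetalised by methanol. The prenyl group stands next to a methyl ether, not a free hydroxyl, so acid-induced chroman formation has no partner, and these are the usual conditions for acetal removal from prenylated flavonoids.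

Compound list

1 | phloroglucinol (benzene-1,3,5-triol) | Oc1cc(O)cc(O)c1 | starting material
2 | 3,5-bis(methoxymethoxy)phenol | COCOc1cc(O)cc(OCOC)c1 | intermediate
3 | 2-(3-bromo-4-methoxyphenyl)acetic acid | OC(=O)Cc1ccc(OC)c(Br)c1 | starting material
4 | 4,4,5,5-tetramethyl-2-(3-methylbut-2-enyl)-1,3,2-dioxaborolane | CC(C)=CCB1OC(C)(C)C(C)(C)O1 | starting material
5 | 2-[4-methoxy-3-(3-methylbut-2-enyl)phenyl]acetic acid | COc1ccc(CC(=O)O)cc1CC=C(C)C | intermediate
6 | dilithium 2-[4-methoxy-3-(3-methylbut-2-enyl)phenyl]ethene-1,1-bis(olate) | [Li+].[Li+].COc1ccc(C=C([O-])[O-])cc1CC=C(C)C | intermediate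
7 | 2-[4-methoxy-3-(3-methylbut-2-enyl)phenyl]propanedioic acid | COc1ccc(C(C(=O)O)C(=O)O)cc1CC=C(C)C | intermediate
8 | 2,4,6-trichlorophenol | Oc1c(Cl)cc(Cl)cc1Cl | starting material
9 | bis(2,4,6-trichlorophenyl) 2-[4-methoxy-3-(3-methylbut-2-enyl)phenyl]propanedioate | COc1ccc(C(C(=O)Oc2c(Cl)cc(Cl)cc2Cl)C(=O)Oc2c(Cl)cc(Cl)cc2Cl)cc1CC=C(C)C | intermediate
10 | 2,4,6-trichlorophenyl 2-[4-methoxy-3-(3-methylbut-2-enyl)phenyl]-3-oxoprop-2-enoate | COc1ccc(C(=C=O)C(=O)Oc2c(Cl)cc(Cl)cc2Cl)cc1CC=C(C)C | intermediate
11 | 1-[3,5-bis(methoxymethoxy)phenyl] 3-(2,4,6-trichlorophenyl) 2-[4-methoxy-3-(3-methylbut-2-enyl)phenyl]propanedioate (racemic) | COCOc1cc(OCOC)cc(OC(=O)C(c2ccc(OC)c(CC=C(C)C)c2)C(=O)Oc2c(Cl)cc(Cl)cc2Cl)c1 | intermediate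
12 | 3,5-bis(methoxymethoxy)phenyl 2-[4-methoxy-3-(3-methylbut-2-enyl)phenyl]-3-oxoprop-2-enoate | COCOc1cc(OCOC)cc(OC(=O)C(=C=O)c2ccc(OC)c(CC=C(C)C)c2)c1 | intermediate
13 | 4-hydroxy-3-[4-methoxy-3-(3-methylbut-2-enyl)phenyl]-5,7-bis(methoxymethoxy)chromen-2-one | COCOc1cc(OCOC)c2c(O)c(-c3ccc(OC)c(CC=C(C)C)c3)c(=O)oc2c1 | intermediate
14 | 4-methoxy-3-[4-methoxy-3-(3-methylbut-2-enyl)phenyl]-5,7-bis(methoxymethoxy)chromen-2-one | COCOc1cc(OCOC)c2c(OC)c(-c3ccc(OC)c(CC=C(C)C)c3)c(=O)oc2c1 | intermediate
15 | 4-methoxy-3-[4-methoxy-3-(3-methylbut-2-enyl)phenyl]-5,7-bis(methoxymethoxy)-2H-chromen-2-ol (racemic) | COCOc1cc(OCOC)c2c(c1)OC(O)C(c1ccc(OC)c(CC=C(C)C)c1)=C2OC | intermediate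
16 | 4-methoxy-3-[4-methoxy-3-(3-methylbut-2-enyl)phenyl]-5,7-bis(methoxymethoxy)chromenylium chloride | COCOc1cc(OCOC)c2c(OC)c(-c3ccc(OC)c(CC=C(C)C)c3)c[o+]c2c1.[Cl-] | intermediate
17 | 3-[4-methoxy-3-(3-methylbut-2-enyl)phenyl]-5,7-bis(methoxymethoxy)chromen-4-one | COCOc1cc(OCOC)c2c(c1)occ(-c1ccc(OC)c(CC=C(C)C)c1)c2=O | intermediate
18 | 5,7-dihydroxy-3-[4-methoxy-3-(3-methylbut-2-enyl)phenyl]chromen-4-one | COc1ccc(-c2coc3cc(O)cc(O)c3c2=O)cc1CC=C(C)C | target

Total step count: 8. Longest linear sequence: 7 steps (3 to 18, steps 2 to 8); step 1 is a one-step branch.

Steps least certain to work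

Step 5 (key step). The most likely failure is loss or migration of the methoxymethyl acetals as the hot medium turns weakly acidic, since two equivalents of 8 and the vinylogous acid 13 accumulate; the freed hydroxyls would then be acylated further. A second possibility is interception of 12 at oxygen by another molecule of 2 before it cyclises. The fallback sets out from 1 and 9 and comes back at 18. The condensation would be run with unprotected 1 in excess (dioxane, 100 °C), which has no acid-labile group and a still more nucleophilic ortho carbon, to give 4,5,7-trihydroxy-3-[4-methoxy-3-(3-methylbut-2-enyl)phenyl]chromen-2-one F1. Exhaustive alkylation with MOMCl/iPr2NEt would cap the two phenols and the C4 hydroxyl together as 3-[4-methoxy-3-(3-methylbut-2-enyl)phenyl]-4,5,7-tris(methoxymethoxy)chromen-2-one F2. iBu2AlH at −78 °C would give the lactol 3-[4-methoxy-3-(3-methylbut-2-enyl)phenyl]-4,5,7-tris(methoxymethoxy)-2H-chromen-2-ol F3, and the conditions of step 8 would remove all three acetals and dehydrate to 18. This variant makes steps 1 and 6 unnecessary but risks double annulation of 1, which is why 1 is used in excess.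

Step 2. The most likely failure is erosion of the linear selectivity, by reductive elimination from the tertiary allylpalladium isomer before it equilibrates; this would give the 1,1-dimethylallyl isomer, which is hard to separate. Protodeboronation of 4 is the second concern. The fallback sets out from 3 and comes back at 5, and reverses the polarity so that the prenyl unit is the electrophile. Esterification (MeOH, H2SO4) would give methyl 2-(3-bromo-4-methoxyphenyl)acetate F4. Miyaura borylation (B2pin2, PdCl2(dppf), KOAc, dioxane, 85 °C) would give methyl 2-[4-methoxy-3-(4,4,5,5-tetramethyl-1,3,2-dioxaborolan-2-yl)phenyl]acetate F5. Coupling with 1-bromo-3-methylbut-2-ene (Pd(PPh3)4, K2CO3, THF/H2O) passes through a π-allylpalladium complex that should reductively eliminate at its unsubstituted terminus, giving methyl 2-[4-methoxy-3-(3-methylbut-2-enyl)phenyl]acetate F6, and LiOH would return 5.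

Step 4. The most likely failure is decarboxylation at the mono-activated stage, or incomplete second esterification with the hindered and weakly nucleophilic 8; the resulting arylacetate and half-ester impurities would spoil step 5. The robust POCl3 procedure cannot be applied to 7 because of the alkene. The fallback sets out from 3 and comes back at 14, and moves the prenylation behind the ring construction. Dianion carboxylation of 3 as in step 3 would give 2-(3-bromo-4-methoxyphenyl)propanedioic acid F7. Heating with 8 and POCl3 (90 °C) would give bis(2,4,6-trichlorophenyl) 2-(3-bromo-4-methoxyphenyl)propanedioate F8. Condensation with 2 as in step 5 would give 3-(3-bromo-4-methoxyphenyl)-4-hydroxy-5,7-bis(methoxymethoxy)chromen-2-one F9, and methylation as in step 6 would give 3-(3-bromo-4-methoxyphenyl)-4-methoxy-5,7-bis(methoxymethoxy)chromen-2-one F10. Coupling with 4 under the conditions of step 2 would then give 14, any opened lactone reclosing on acidic work-up.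

Step 6. The most likely failure is alkylation at O2 in competition with O4, because the C4 oxygen is crowded by the C5 acetal and by ring B; the resulting 2-methoxychromone cannot be carried on. The fallback sets out from 13 and comes back at 17: C2 is excised and put back at the right oxidation level. Aqueous KOH in ethanol at reflux would open the lactone of 13, and the β-keto acid would decarboxylate to 1-[2-hydroxy-4,6-bis(methoxymethoxy)phenyl]-2-[4-methoxy-3-(3-methylbut-2-enyl)phenyl]ethanone F11. Me2NCH(OMe)2 in toluene at 90 °C would add the missing carbon at the active methylene, and the phenol would close onto the enaminone to give 17, isolated in this case. The conditions of step 8 would convert 17 into 18, so steps 6 and 7 are bypassed.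

Step 7. The most likely failure is collapse of the aluminium hemiacetal during the reduction, since the phenoxide of ring A is a good leaving group; the liberated enal would then be reduced on to the allylic alcohol. The fallback sets out from 14 and comes back at 15: over-reduction is accepted and corrected by oxidation. Excess iBu2AlH (3 equiv, −78 to 0 °C) would take 14 fully to 2-[(E)-3-hydroxy-1-methoxy-2-[4-methoxy-3-(3-methylbut-2-enyl)phenyl]prop-1-enyl]-3,5-bis(methoxymethoxy)phenol F12. MnO2 in CH2Cl2 should oxidise only the allylic alcohol, and the hydroxy enal, with phenol and aldehyde held cis by the double bond, would close to 15.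

Further compounds

F1 | step 5 | 4,5,7-trihydroxy-3-[4-methoxy-3-(3-methylbut-2-enyl)phenyl]chromen-2-one | COc1ccc(-c2c(O)c3c(O)cc(O)cc3oc2=O)cc1CC=C(C)C
F2 | step 5 | 3-[4-methoxy-3-(3-methylbut-2-enyl)phenyl]-4,5,7-tris(methoxymethoxy)chromen-2-one | COCOc1cc(OCOC)c2c(OCOC)c(-c3ccc(OC)c(CC=C(C)C)c3)c(=O)oc2c1
F3 | step 5 | 3-[4-methoxy-3-(3-methylbut-2-enyl)phenyl]-4,5,7-tris(methoxymethoxy)-2H-chromen-2-ol (racemic) | COCOc1cc(OCOC)c2c(c1)OC(O)C(c1ccc(OC)c(CC=C(C)C)c1)=C2OCOC
F4 | step 2 | methyl 2-(3-bromo-4-methoxyphenyl)acetate | COC(=O)Cc1ccc(OC)c(Br)c1
F5 | step 2 | methyl 2-[4-methoxy-3-(4,4,5,5-tetramethyl-1,3,2-dioxaborolan-2-yl)phenyl]acetate | COC(=O)Cc1ccc(OC)c(B2OC(C)(C)C(C)(C)O2)c1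
F6 | step 2 | methyl 2-[4-methoxy-3-(3-methylbut-2-enyl)phenyl]acetate | COC(=O)Cc1ccc(OC)c(CC=C(C)C)c1
F7 | step 4 | 2-(3-bromo-4-methoxyphenyl)propanedioic acid | COc1ccc(C(C(=O)O)C(=O)O)cc1Br
F8 | step 4 | bis(2,4,6-trichlorophenyl) 2-(3-bromo-4-methoxyphenyl)propanedioate | COc1ccc(C(C(=O)Oc2c(Cl)cc(Cl)cc2Cl)C(=O)Oc2c(Cl)cc(Cl)cc2Cl)cc1Br
F9 | step 4 | 3-(3-bromo-4-methoxyphenyl)-4-hydroxy-5,7-bis(methoxymethoxy)chromen-2-one | COCOc1cc(OCOC)c2c(O)c(-c3ccc(OC)c(Br)c3)c(=O)oc2c1
F10 | step 4 | 3-(3-bromo-4-methoxyphenyl)-4-methoxy-5,7-bis(methoxymethoxy)chromen-2-one | COCOc1cc(OCOC)c2c(OC)c(-c3ccc(OC)c(Br)c3)c(=O)oc2c1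
F11 | step 6 | 1-[2-hydroxy-4,6-bis(methoxymethoxy)phenyl]-2-[4-methoxy-3-(3-methylbut-2-enyl)phenyl]ethanone | COCOc1cc(O)c(C(=O)Cc2ccc(OC)c(CC=C(C)C)c2)c(OCOC)c1
F12 | step 7 | 2-[(E)-3-hydroxy-1-methoxy-2-[4-methoxy-3-(3-methylbut-2-enyl)phenyl]prop-1-enyl]-3,5-bis(methoxymethoxy)phenol | COCOc1cc(O)c(/C(OC)=C(\CO)c2ccc(OC)c(CC=C(C)C)c2)c(OCOC)c1
A1 | alternative 1 | 3-(3-bromo-4-methoxyphenyl)-5,7-di(propan-2-yloxy)chromen-4-one | CC(C)Oc1cc(OC(C)C)c2c(c1)occ(-c1ccc(OC)c(Br)c1)c2=O
A2 | alternative 1 | (Z)-2-(3-bromo-4-methoxyphenyl)-3-[3,5-di(propan-2-yloxy)phenoxy]prop-2-enoic acid | CC(C)Oc1cc(OC(C)C)cc(O/C=C(\C(=O)O)c2ccc(OC)c(Br)c2)c1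
A3 | alternative 1 | 3-(3-bromo-4-methoxyphenyl)-5,7-dihydroxychromen-4-one | COc1ccc(-c2coc3cc(O)cc(O)c3c2=O)cc1Br
A4 | alternative 2 | cis-4-[5,7-bis(methoxymethoxy)-4-oxochromen-3-yl]-6-(3-methylbut-2-enyl)cyclohex-2-en-1-one (racemic, one enantiomer drawn) | O=C1C=C[C@@H](c2coc3cc(OCOC)cc(OCOC)c3c2=O)C[C@H]1CC=C(C)C
A5 | alternative 2 | 2-[5,7-bis(methoxymethoxy)-4-oxochromen-3-yl]acetaldehyde | COCOc1cc(OCOC)c2c(c1)occ(CC=O)c2=O
A6 | alternative 2 | 6-methyl-3-methylidenehept-5-en-2-one | CC(=O)C(=C)CC=C(C)C
A7 | alternative 3 | 5-hydroxy-3-[4-methoxy-3-(3-methylbut-2-enyl)phenyl]-7-(triisopropylsilyloxy)chromen-4-one | CC(C)[Si](Oc1cc(O)c2c(c1)occ(-c1ccc(OC)c(CC=C(C)C)c1)c2=O)(C(C)C)C(C)C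
A8 | alternative 3 | 2-(2-diazoacetyl)-5-[4-methoxy-3-(3-methylbut-2-enyl)phenyl]pyran-4-one | COc1ccc(-c2coc(C(=O)C=[N+]=[N-])cc2=O)cc1CC=C(C)C
A9 | alternative 3 | ethynyloxy-tri(propan-2-yl)silane | C#CO[Si](C(C)C)(C(C)C)C(C)C
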